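**Retrosynthetic overview**

1. The target comes from its silyl ether, made by chloride opening of an oxygen-bridged bromide. That bromide comes from bromoetherification of a 1-substituted 4-methylcyclohex-3-en-1-ol, so the tertiary OH places Br (C3) and Cl (C4) of the cyclohexane.
2. That cyclohexenol comes, by allylic oxidation and reductive 1,3-transposition, from its ring-alkene isomer. The isomer is made in the key step, a formal [3+3] ring expansion of a cyclopropanol with a (Z)-γ-borylated allyl chloride. One flask forms C3–C4 (copper SN2′) and C1–C6 (allylboration) of the cyclohexane.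
3. Enabling feature: the cyclopropanol ring built from cyclohexane C1 (carbinol), C2 and C3. Its strained C1–C3 bond opens to a zinc homoenolate, so C3 is a nucleophile and C1 a ketone electrophile. These match the electrophilic boron-bearing carbon (C4) and the nucleophilic CH2 terminus (C6) of the allyl reagent.
4. The cyclopropanol comes from a methyl ketone. The ketone comes from a semipinacol methyl shift of an epoxy alcohol, made by Shapiro/acetone chemistry after CBS desymmetrisation of 2,2-dimethylcyclopentane-1,3-dione; Br enters by SN2 inversion.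
5. Ring order: cyclopentane (from the start), epoxide (temporary), cyclopropane (temporary), cyclohexene (key step), oxa-bridge (temporary).

Key step: step 14

Remark: locants C1–C6 of the six-membered ring in the Why lines are those of the target (C1 carbinol carbon, C3 CHBr, C4 C(CH3)Cl).
Remark: 22 and 23 are carried as mixtures of both configurations at ring carbon C3; their SMILES leave this centre open because both converge on 24.
Abbreviations: TBS = tert-butyl(dimethyl)silyl; pin = pinacolato; R = (1S,3S,5R)-3-bromo-5-(TBS-oxy)-1,2,2-trimethylcyclopentyl.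

**Step 1**
Reactants: 1 2,2-dimethylcyclopentane-1,3-dione
Product: 2 (3R)-3-hydroxy-2,2-dimethylcyclopentan-1-one
Conditions: (S)-2-methyl-CBS-oxazaborolidine (20 mol %), catecholborane, toluene, −78 °C; aq NaOH work-up
Reagents that add atoms: none
Why: Corey–Bakshi–Shibata reduction of one of the two homotopic carbonyls; with the quaternary side as the large group the (S)-catalyst should set C3 as R.

**Step 2**
Reactants: 2 (3R)-3-hydroxy-2,2-dimethylcyclopentan-1-one
Product: 3 (3R)-3-(benzyloxy)-2,2-dimethylcyclopentan-1-one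
Conditions: benzyl 2,2,2-trichloroacetimidate, TfOH (cat.), CH2Cl2–cyclohexane, 0 °C to rt
Reagents that add atoms: benzyl 2,2,2-trichloroacetimidate, ClC(Cl)(Cl)C(=N)OCc1ccccc1
Why: Acid-catalysed imidate benzylation avoids base and therefore retro-aldol opening of the β-hydroxy ketone; the ether later shields one ring face.

**Step 3**
Reactants: 3 (3R)-3-(benzyloxy)-2,2-dimethylcyclopentan-1-one
Product: 4 (E)-2,4,6-tri(propan-2-yl)benzenesulfonylhydrazone of 3
Conditions: 2,4,6-tri(propan-2-yl)benzenesulfonohydrazide, THF, HCl (cat.), rt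
Reagents that add atoms: 2,4,6-tri(propan-2-yl)benzenesulfonohydrazide, CC(C)c1cc(C(C)C)c(S(=O)(=O)NN)c(C(C)C)c1
Why: Hydrazone condensation gives the Shapiro precursor; the ketone has a single α-CH2, so the later deprotonation is regiodefined.

**Step 4**
Reactants: 4 (E)-2,4,6-tri(propan-2-yl)benzenesulfonylhydrazone of 3
Product: 6 2-[(4R)-4-(benzyloxy)-5,5-dimethylcyclopent-1-en-1-yl]propan-2-ol, via vinyllithium 5 (not isolated)
Conditions: n-BuLi (2.2 equiv), THF–TMEDA, −78 to 0 °C; then acetone, −78 °C; aq NH4Cl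
Reagents that add atoms: acetone, CC(C)=O
Why: Shapiro reaction: double deprotonation with loss of dinitrogen and sulfinate gives vinyllithium 5 at the former carbonyl carbon, which adds to acetone to give the tertiary allylic alcohol.

**Step 5**
Reactants: 6 2-[(4R)-4-(benzyloxy)-5,5-dimethylcyclopent-1-en-1-yl]propan-2-ol
Product: 7 2-[(1S,3R,5R)-3-(benzyloxy)-2,2-dimethyl-6-oxabicyclo[3.1.0]hexan-1-yl]propan-2-ol
Conditions: 3-chloroperbenzoic acid, NaHCO3, CH2Cl2, 0 °C
Reagents that add atoms: 3-chloroperbenzoic acid, O=C(OO)c1cccc(Cl)c1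
Why: Peracid (Prilezhaev) epoxidation of the trisubstituted alkene should occur on the ring face opposite to the benzyloxy group, which sets both epoxide carbons relative to C3 of the ring.

**Step 6**
Reactants: 7 2-[(1S,3R,5R)-3-(benzyloxy)-2,2-dimethyl-6-oxabicyclo[3.1.0]hexan-1-yl]propan-2-ol
Product: 8 1-[(1S,3R,5R)-3-(benzyloxy)-5-hydroxy-1,2,2-trimethylcyclopentyl]ethan-1-one
Conditions: BF3·OEt2, CH2Cl2, −78 °C
Reagents that add atoms: none
Why: Semipinacol rearrangement of the 2,3-epoxy alcohol: a methyl group migrates to the epoxide carbon anti to the breaking C–O bond, so the new quaternary carbon carries CH3 trans and acetyl cis to the new secondary hydroxyl.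

**Step 7**
Reactants: 8 1-[(1S,3R,5R)-3-(benzyloxy)-5-hydroxy-1,2,2-trimethylcyclopentyl]ethan-1-one
Product: 9 1-[(1S,3R,5R)-3-(benzyloxy)-5-(TBS-oxy)-1,2,2-trimethylcyclopentyl]ethan-1-one
Conditions: TBSOTf, 2,6-lutidine, CH2Cl2, −78 to 0 °C
Reagents that add atoms: tert-butyl(dimethyl)silyl trifluoromethanesulfonate, CC(C)(C)[Si](C)(C)OS(=O)(=O)C(F)(F)F
Why: Silylation of the hindered β-hydroxyl with the silyl triflate blocks retro-aldol cleavage and keeps this oxygen out of the later Mitsunobu step.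

**Step 8**
Reactants: 9 1-[(1S,3R,5R)-3-(benzyloxy)-5-(TBS-oxy)-1,2,2-trimethylcyclopentyl]ethan-1-one
Product: 10 1-[(1S,3R,5R)-3-hydroxy-5-(TBS-oxy)-1,2,2-trimethylcyclopentyl]ethan-1-one
Conditions: H2 (1 atm), Pd/C (10 wt %), EtOAc, rt
Reagents that add atoms: none
Why: Hydrogenolysis of the benzyl ether; the ketone and silyl ether are inert under these conditions.

**Step 9**
Reactants: 10 1-[(1S,3R,5R)-3-hydroxy-5-(TBS-oxy)-1,2,2-trimethylcyclopentyl]ethan-1-one
Product: 12 1-[(1S,3S,5R)-3-bromo-5-(TBS-oxy)-1,2,2-trimethylcyclopentyl]ethan-1-one (R–C(=O)CH3), via triflate 11 (not isolated)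
Conditions: Tf2O, pyridine, CH2Cl2, −30 °C; then n-Bu4NBr, −30 °C to rt
Reagents that add atoms: tetrabutylammonium bromide, CCCC[N+](CCCC)(CCCC)CCCC.[Br-]
Why: SN2 displacement of the secondary triflate by bromide with inversion places bromine cis to the silyloxy and acetyl groups; the triflate is chosen because the carbon sits next to a quaternary centre.

**Step 10**
Reactants: 12 R–C(=O)CH3
Product: 13 trimethylsilyl enol ether R–C(=CH2)OSi(CH3)3
Conditions: LiN(i-Pr)2, THF, −78 °C; then Me3SiCl
Reagents that add atoms: chlorotrimethylsilane, C[Si](C)(C)Cl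
Why: Kinetic enolisation of the methyl ketone at its only enolisable position followed by O-silylation.

**Step 11**
Reactants: 13 trimethylsilyl enol ether R–C(=CH2)OSi(CH3)3
Product: 15 1-R-cyclopropan-1-ol, via siloxycyclopropane 14 (not isolated)
Conditions: Et2Zn, CH2I2, CH2Cl2, 0 °C to rt; then K2CO3 (cat.), MeOH, 0 °C
Reagents that add atoms: diiodomethane, ICI
Why: Simmons–Smith (Furukawa) cyclopropanation of the electron-rich silyl enol ether and mild methanolysis of the trimethylsilyl ether give the cyclopropanol, a masked β-metallo ketone.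

**Step 12**
Reactants: 16 but-2-yn-1-ol
Product: 17 (2Z)-3-(pinB)but-2-en-1-ol
Conditions: B2pin2, CuCl (5 mol %), NaOt-Bu (10 mol %), Xantphos (5 mol %), MeOH, THF, rt
Reagents that add atoms: bis(pinacolato)diboron, CC1(C)OB(OC1(C)C)B1OC(C)(C)C(C)(C)O1
Why: Copper-catalysed syn-borylcupration and protonation of the propargylic alcohol should place boron on the alkyne carbon remote from the CH2OH group and give the Z-alkene.

**Step 13**
Reactants: 17 (2Z)-3-(pinB)but-2-en-1-ol
Product: 18 2-[(2Z)-4-chlorobut-2-en-2-yl]-4,4,5,5-tetramethyl-1,3,2-dioxaborolane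
Conditions: N-chlorosuccinimide, PPh3, CH2Cl2, −20 to 0 °C
Reagents that add atoms: N-chlorosuccinimide, O=C1CCC(=O)N1Cl
Why: Appel-type chlorination of the primary allylic alcohol by SN2 leaves the alkenylboronate untouched.

**Step 14**
Reactants: 15 1-R-cyclopropan-1-ol; 18 2-[(2Z)-4-chlorobut-2-en-2-yl]-4,4,5,5-tetramethyl-1,3,2-dioxaborolane
Product: 21 (1S)-4-methyl-1-R-cyclohex-3-en-1-ol (double bond on the ring arm made at C6), via zinc homoenolate 19 (not isolated), via tertiary allylboronate 20 (not isolated)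
Conditions: Et2Zn (2.0 equiv), THF, 0 °C to rt; then CuCl (10 mol %), BINOL-derived N,N-bis(1-phenylethyl)phosphoramidite (12 mol %, one enantiomer of the all-like diastereomer), 18, −40 °C to rt; then 50 °C; aq NH4Cl
Reagents that add atoms: none
Why: Proposed new method: Et2Zn converts 15 into its zinc alkoxide, whose strained C1–C3 cyclopropane bond opens to homoenolate 19 (ketone carbon C1 three atoms from the C3–Zn carbon); after transmetallation to copper this carbon attacks the boron-bearing γ-carbon of 18 in an anti-SN2′ substitution (C3–C4 bond) to give tertiary allylboronate 20, whose CH2= terminus then adds to the regenerated ketone through a closed six-membered allylboration transition state (C1–C6 bond) to give the borate of 21. The closest known reaction types are the copper-mediated SN2′ allylation of cyclopropanol-derived zinc homoenolates, the copper-catalysed SN2′ alkylation of 3-halopropenylboronates to α-substituted allylboronates that allylate carbonyl compounds in the same flask, and intramolecular carbonyl allylboration; their merger into a formal [3+3] ring expansion of a cyclopropanol is untested. The six-membered ring closes when boron on C4 binds the ketone oxygen and C6 bonds to C1 in a boat-like, bicyclo[2.2.2]-type array bridged by the C2–C3 tether, which leaves the new double bond endocyclic (C4=C5). The only new stereocentre of 21, C1, is controlled by the configuration at the boron-bearing carbon of 20 (S), because boron can deliver C6 to only one face of the ketone; that configuration is set by the chiral copper catalyst and the Z geometry of 18, the step being written for the ligand enantiomer that gives this sense, and the remote cyclopentane stereocentres take no part. The step needs transfer of the homoenolate rather than an ethyl group, γ- over α-substitution and facial control at C4, which copper–phosphoramidite catalysis of dialkylzinc SN2′ reactions is expected to provide, and it needs cyclisation to outrun β-hydride loss or intermolecular allylation, which the intramolecular transition state and the Lewis acidic zinc salts should secure.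

**Step 15**
Reactants: 21 (1S)-4-methyl-1-R-cyclohex-3-en-1-ol
Product: 22 (1R,3RS)-4-methyl-1-R-cyclohex-4-ene-1,3-diol
Conditions: SeO2 (0.5 equiv), t-BuOOH, CH2Cl2, rt
Reagents that add atoms: tert-butyl hydroperoxide, CC(C)(C)OO
Why: Selenium dioxide allylic oxidation (ene reaction then [2,3]-sigmatropic shift) should hydroxylate the ring CH2 on the more substituted alkene carbon, which is C3, the former cyclopropane carbon; either epimer serves.

**Step 16**
Reactants: 22 (1R,3RS)-4-methyl-1-R-cyclohex-4-ene-1,3-diol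
Product: 24 (1R)-4-methyl-1-R-cyclohex-3-en-1-ol (double bond C3=C4 of the target numbering), via allylic diazene 23 (not isolated)
Conditions: 2-nitrobenzenesulfonohydrazide, PPh3, diethyl azodicarboxylate, THF, −30 °C to rt
Reagents that add atoms: none
Why: Mitsunobu displacement by the sulfonohydrazide, loss of sulfinic acid and retro-ene loss of dinitrogen from allylic diazene 23 move the double bond to C3=C4 regiospecifically and remove the oxygen, so both epimers of 22 converge and C1 is untouched.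

**Step 17**
Reactants: 24 (1R)-4-methyl-1-R-cyclohex-3-en-1-ol
Product: 25 (1S,2S,4R)-2-bromo-1-methyl-4-R-7-oxabicyclo[2.2.1]heptane
Conditions: N-bromosuccinimide, CH2Cl2, 0 °C, dark
Reagents that add atoms: N-bromosuccinimide, O=C1CCC(=O)N1Br
Why: Bromoetherification: only the bromonium ion on the face opposite to the tertiary hydroxyl can be opened intramolecularly at the methyl-bearing carbon C4, which fixes bromine at C3 anti to the new oxygen bridge.

**Step 18**
Reactants: 25 (1S,2S,4R)-2-bromo-1-methyl-4-R-7-oxabicyclo[2.2.1]heptane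
Product: 26 (1R,3S,4S)-3-bromo-4-chloro-4-methyl-1-R-cyclohexan-1-ol
Conditions: TiCl4, CH2Cl2, −78 to −40 °C; aq NaHCO3
Reagents that add atoms: titanium tetrachloride, Cl[Ti](Cl)(Cl)Cl
Why: Lewis acid ether cleavage at the tertiary C4–O bond, assisted by the antiperiplanar bromine, should return chloride from titanium on the face the oxygen leaves (retention), giving Cl cis to OH and trans to Br; a bromine-shifted diaxial isomer should equilibrate through the same bromonium ion to this diequatorial product.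

**Step 19**
Reactants: 26 (1R,3S,4S)-3-bromo-4-chloro-4-methyl-1-R-cyclohexan-1-ol
Product: 27 (1R,3S,4S)-3-bromo-1-[(1S,3S,5R)-3-bromo-5-hydroxy-1,2,2-trimethylcyclopentyl]-4-chloro-4-methylcyclohexan-1-ol (CNP0158757.1)
Conditions: HF·pyridine, THF, 0 °C to rt
Reagents that add atoms: none
Why: Fluoride-mediated desilylation under non-basic conditions frees the secondary alcohol without touching the tertiary chloride or the secondary bromides.

**Compound list**

1 | 2,2-dimethylcyclopentane-1,3-dione | CC1(C)C(=O)CCC1=O | starting material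
2 | (3R)-3-hydroxy-2,2-dimethylcyclopentan-1-one | CC1(C)[C@H](O)CCC1=O | intermediate
3 | (3R)-3-(benzyloxy)-2,2-dimethylcyclopentan-1-one | CC1(C)[C@H](OCc2ccccc2)CCC1=O | intermediate
4 | N'-[(1E,3R)-3-(benzyloxy)-2,2-dimethylcyclopentylidene]-2,4,6-tri(propan-2-yl)benzenesulfonohydrazide | CC1(C)[C@H](OCc2ccccc2)CC/C1=N\NS(=O)(=O)c1c(C(C)C)cc(C(C)C)cc1C(C)C | intermediate
5 | [(4R)-4-(benzyloxy)-5,5-dimethylcyclopent-1-en-1-yl]lithium | [Li]C1=CC[C@@H](OCc2ccccc2)C1(C)C | intermediate
6 | 2-[(4R)-4-(benzyloxy)-5,5-dimethylcyclopent-1-en-1-yl]propan-2-ol | CC(C)(O)C1=CC[C@@H](OCc2ccccc2)C1(C)C | intermediate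
7 | 2-[(1S,3R,5R)-3-(benzyloxy)-2,2-dimethyl-6-oxabicyclo[3.1.0]hexan-1-yl]propan-2-ol | CC(C)(O)[C@@]12O[C@@H]1C[C@@H](OCc1ccccc1)C2(C)C | intermediate
8 | 1-[(1S,3R,5R)-3-(benzyloxy)-5-hydroxy-1,2,2-trimethylcyclopentyl]ethan-1-one | CC1(C)[C@H](OCc2ccccc2)C[C@@H](O)[C@@]1(C)C(C)=O | intermediate
9 | 1-[(1S,3R,5R)-3-(benzyloxy)-5-{[tert-butyl(dimethyl)silyl]oxy}-1,2,2-trimethylcyclopentyl]ethan-1-one | CC1(C)[C@H](OCc2ccccc2)C[C@@H](O[Si](C)(C)C(C)(C)C)[C@@]1(C)C(C)=O | intermediate
10 | 1-[(1S,3R,5R)-5-{[tert-butyl(dimethyl)silyl]oxy}-3-hydroxy-1,2,2-trimethylcyclopentyl]ethan-1-one | CC1(C)[C@H](O)C[C@@H](O[Si](C)(C)C(C)(C)C)[C@@]1(C)C(C)=O | intermediate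
11 | (1R,3S,4R)-3-acetyl-4-{[tert-butyl(dimethyl)silyl]oxy}-2,2,3-trimethylcyclopentyl trifluoromethanesulfonate | CC1(C)[C@H](OS(=O)(=O)C(F)(F)F)C[C@@H](O[Si](C)(C)C(C)(C)C)[C@@]1(C)C(C)=O | intermediate
12 | 1-[(1S,3S,5R)-3-bromo-5-{[tert-butyl(dimethyl)silyl]oxy}-1,2,2-trimethylcyclopentyl]ethan-1-one | CC1(C)[C@@H](Br)C[C@@H](O[Si](C)(C)C(C)(C)C)[C@@]1(C)C(C)=O | intermediate
13 | ({1-[(1S,3S,5R)-3-bromo-5-{[tert-butyl(dimethyl)silyl]oxy}-1,2,2-trimethylcyclopentyl]ethenyl}oxy)(trimethyl)silane | CC1(C)[C@@H](Br)C[C@@H](O[Si](C)(C)C(C)(C)C)[C@@]1(C)C(=C)O[Si](C)(C)C | intermediate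
14 | {1-[(1S,3S,5R)-3-bromo-5-{[tert-butyl(dimethyl)silyl]oxy}-1,2,2-trimethylcyclopentyl]cyclopropoxy}(trimethyl)silane | CC1(C)[C@@H](Br)C[C@@H](O[Si](C)(C)C(C)(C)C)[C@@]1(C)C1(O[Si](C)(C)C)CC1 | intermediate
15 | 1-[(1S,3S,5R)-3-bromo-5-{[tert-butyl(dimethyl)silyl]oxy}-1,2,2-trimethylcyclopentyl]cyclopropan-1-ol | CC1(C)[C@@H](Br)C[C@@H](O[Si](C)(C)C(C)(C)C)[C@@]1(C)C1(O)CC1 | intermediate
16 | but-2-yn-1-ol | CC#CCO | starting material
17 | (2Z)-3-(4,4,5,5-tetramethyl-1,3,2-dioxaborolan-2-yl)but-2-en-1-ol | OC/C=C(\C)B1OC(C)(C)C(C)(C)O1 | intermediate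
18 | 2-[(2Z)-4-chlorobut-2-en-2-yl]-4,4,5,5-tetramethyl-1,3,2-dioxaborolane | ClC/C=C(\C)B1OC(C)(C)C(C)(C)O1 | intermediate
19 | {3-[(1S,3S,5R)-3-bromo-5-{[tert-butyl(dimethyl)silyl]oxy}-1,2,2-trimethylcyclopentyl]-3-oxopropyl}(ethyl)zinc | CC1(C)[C@@H](Br)C[C@@H](O[Si](C)(C)C(C)(C)C)[C@@]1(C)C(=O)CC[Zn]CC | intermediate
20 | (4S)-1-[(1S,3S,5R)-3-bromo-5-{[tert-butyl(dimethyl)silyl]oxy}-1,2,2-trimethylcyclopentyl]-4-methyl-4-(4,4,5,5-tetramethyl-1,3,2-dioxaborolan-2-yl)hex-5-en-1-one | CC1(C)[C@@H](Br)C[C@@H](O[Si](C)(C)C(C)(C)C)[C@@]1(C)C(=O)CC[C@@](C)(B1OC(C)(C)C(C)(C)O1)C=C | intermediate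
21 | (1S)-1-[(1S,3S,5R)-3-bromo-5-{[tert-butyl(dimethyl)silyl]oxy}-1,2,2-trimethylcyclopentyl]-4-methylcyclohex-3-en-1-ol | CC1(C)[C@@H](Br)C[C@@H](O[Si](C)(C)C(C)(C)C)[C@@]1(C)[C@@]1(O)CC=C(C)CC1 | intermediate
22 | (1R,3RS)-1-[(1S,3S,5R)-3-bromo-5-{[tert-butyl(dimethyl)silyl]oxy}-1,2,2-trimethylcyclopentyl]-4-methylcyclohex-4-ene-1,3-diol | CC1(C)[C@@H](Br)C[C@@H](O[Si](C)(C)C(C)(C)C)[C@@]1(C)[C@@]1(O)CC=C(C)C(O)C1 | intermediate
23 | (1R,3RS)-1-[(1S,3S,5R)-3-bromo-5-{[tert-butyl(dimethyl)silyl]oxy}-1,2,2-trimethylcyclopentyl]-3-diazenyl-4-methylcyclohex-4-en-1-ol | CC1(C)[C@@H](Br)C[C@@H](O[Si](C)(C)C(C)(C)C)[C@@]1(C)[C@@]1(O)CC=C(C)C(N=N)C1 | intermediate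
24 | (1R)-1-[(1S,3S,5R)-3-bromo-5-{[tert-butyl(dimethyl)silyl]oxy}-1,2,2-trimethylcyclopentyl]-4-methylcyclohex-3-en-1-ol | CC1(C)[C@@H](Br)C[C@@H](O[Si](C)(C)C(C)(C)C)[C@@]1(C)[C@@]1(O)CCC(C)=CC1 | intermediate
25 | (1S,2S,4R)-2-bromo-4-[(1S,3S,5R)-3-bromo-5-{[tert-butyl(dimethyl)silyl]oxy}-1,2,2-trimethylcyclopentyl]-1-methyl-7-oxabicyclo[2.2.1]heptane | CC1(C)[C@@H](Br)C[C@@H](O[Si](C)(C)C(C)(C)C)[C@@]1(C)[C@]12CC[C@](C)(O1)[C@@H](Br)C2 | intermediate
26 | (1R,3S,4S)-3-bromo-1-[(1S,3S,5R)-3-bromo-5-{[tert-butyl(dimethyl)silyl]oxy}-1,2,2-trimethylcyclopentyl]-4-chloro-4-methylcyclohexan-1-ol | CC1(C)[C@@H](Br)C[C@@H](O[Si](C)(C)C(C)(C)C)[C@@]1(C)[C@@]1(O)CC[C@](C)(Cl)[C@@H](Br)C1 | intermediate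
27 | (1R,3S,4S)-3-bromo-1-[(1S,3S,5R)-3-bromo-5-hydroxy-1,2,2-trimethylcyclopentyl]-4-chloro-4-methylcyclohexan-1-ol | CC1(C)[C@@H](Br)C[C@@H](O)[C@@]1(C)[C@@]1(O)CC[C@](C)(Cl)[C@@H](Br)C1 | target

**Step count and weak points**

Total steps: 19. Longest linear sequence: 17 (steps 1–11 and 14–19); steps 12 and 13 prepare reagent 18.

Step 14 (proposed new method) is the most likely to fail. Copper may transfer the ethyl group instead of the homoenolate. It may substitute at the CH2Cl carbon instead of the boron-bearing carbon, or give poor facial control there. The allylboration of the hindered ketone may also be too slow, leaving the open-chain allylboronate to decompose.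

Step 18 is second. Ionisation may occur at the other bridgehead, next to the quaternary carbon, and lead to skeletal rearrangement. Chloride may be captured at the secondary carbon without later equilibration, or the silyl ether may be lost. The fallback sets out from 25. Acylative ether cleavage with acetyl chloride and ZnCl2 (CH2Cl2, 0 °C) should give (1R,3S,4S)-3-bromo-4-chloro-4-methyl-1-R-cyclohexyl acetate F1. Reductive removal of the tertiary acetate with i-Bu2AlH (CH2Cl2, −78 °C) returns to 26.

Step 16 is third. Mitsunobu activation of the hindered allylic alcohol may stall or divert to elimination or SN2′ substitution before the diazene forms. The fallback sets out from 22. Allylic oxidation with MnO2 (CH2Cl2, rt) should give (5R)-5-hydroxy-2-methyl-5-R-cyclohex-2-en-1-one F2. Condensation with 4-methylbenzenesulfonohydrazide (EtOH, rt) should give the tosylhydrazone of F2, F3. Reduction with catecholborane (CHCl3, 0 °C) and then NaOAc·3H2O at reflux gives the same reductive alkene transposition and returns to 24.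

**Further compounds**

F1 | step 18 | (1R,3S,4S)-3-bromo-1-[(1S,3S,5R)-3-bromo-5-{[tert-butyl(dimethyl)silyl]oxy}-1,2,2-trimethylcyclopentyl]-4-chloro-4-methylcyclohexyl acetate | CC1(C)[C@@H](Br)C[C@@H](O[Si](C)(C)C(C)(C)C)[C@@]1(C)[C@@]1(OC(C)=O)CC[C@](C)(Cl)[C@@H](Br)C1
F2 | step 16 | (5R)-5-[(1S,3S,5R)-3-bromo-5-{[tert-butyl(dimethyl)silyl]oxy}-1,2,2-trimethylcyclopentyl]-5-hydroxy-2-methylcyclohex-2-en-1-one | CC1(C)[C@@H](Br)C[C@@H](O[Si](C)(C)C(C)(C)C)[C@@]1(C)[C@@]1(O)CC=C(C)C(=O)C1
F3 | step 16 | N'-[(5R)-5-[(1S,3S,5R)-3-bromo-5-{[tert-butyl(dimethyl)silyl]oxy}-1,2,2-trimethylcyclopentyl]-5-hydroxy-2-methylcyclohex-2-en-1-ylidene]-4-methylbenzenesulfonohydrazide | CC1(C)[C@@H](Br)C[C@@H](O[Si](C)(C)C(C)(C)C)[C@@]1(C)[C@@]1(O)CC=C(C)C(=NNS(=O)(=O)c2ccc(C)cc2)C1
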